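A direct plan would build a methyl-substituted octalenedione by an enantioselective aldol annulation and mask its saturated ketone (enone ketal A1). It would then add an isopropyl Grignard reagent, dihydroxylate, and turn the decalin into the hydroazulene by a base-induced 1,2-shift of the triol monomesylate A2. Ring B would be finished through the late enone A3. Its weakest points would be:
(i) the isopropyl addition to A1: the C4 carbinol would rest on a weak facial bias from the remote angular methyl group, and the C8 methyl centre would travel as a mixture of epimers for about ten steps;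
(ii) the ring contraction/expansion of A2: the only step that makes the 5–7 core would depend on one conformer of a flexible cis-decalin, with migration of the wrong carbon, epoxide closure and retro-aldol cleavage in base as competitors;
(iii) the hydride reduction of enone A3 that would set C10 last: its face would be a guess on the most precious material, with the aryl ester exposed to the hydride, after about six steps of ketal removal, dehydrogenation and redox change that add little complexity.

The esters are removed first and C5–H/C6–O is read as the hydration of a C5=C6 bond. Ring B is then a cyclohepta-1,4-diene (C5=C6 and C8=C9 flanking the single sp3 carbon C7), which is the product pattern of a cis-divinylcyclopropane rearrangement, and it is cut at C1–C10 and C7–C8.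
Ring A arises first, from the six-membered ring of (S)-terpinen-4-ol by oxidative cleavage and aldol ring contraction, so C4 comes from the chiral pool. Ring B is then closed in one step from vinylcyclopentene 6 and vinyldiazo ester 11.
No Grignard addition sets C4, and no decalin or skeletal shift occurs. C1 and C10 are fixed together by alkene geometry in the key step and not by a late enone reduction, and C8 is never a stereocentre.

Key step: step 6

Remarks. Daucane numbering is used: ring A is C1–C2–C3–C4–C5 and ring B is C1–C5–C6–C7–C8–C9–C10. C1 carries the angular methyl group, C4 the isopropyl group and the tertiary oxygen, and C8 the carbon C14. "α" is the face of H-5 and "β" the face of the C1 methyl group. Rh2(S-DOSP)4 is dirhodium tetrakis[(S)-N-(4-dodecylbenzenesulfonyl)prolinate]. Assumption: (S)-(+)-terpinen-4-ol is commercially available in enantiomerically enriched form; any (R)-enantiomer is removed after step 6, where the chiral catalyst turns it into a separable diastereomer.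

Step 1
Reactants: 1 (S)-(+)-terpinen-4-ol
Product: 2 (S)-terpinen-4-yl triethylsilyl ether
Conditions: Et3SiOTf, 2,6-lutidine, CH2Cl2, 0 °C
Reagents that add atoms: triethylsilyl trifluoromethanesulfonate (CC[Si](CC)(CC)OS(=O)(=O)C(F)(F)F)
Why: Silylation of a hindered tertiary alcohol with a silyl triflate and a hindered pyridine base is standard, the ether keeps the tertiary oxygen from elimination in step 2 and from O–H insertion or ylide rearrangement with the carbenoid in step 6, and the stereocentre (the future C4) is not touched.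

Step 2
Reactants: 2 (S)-terpinen-4-yl triethylsilyl ether
Product: 5 (R)-2-methyl-5-(propan-2-yl)-5-(triethylsilyloxy)cyclopent-1-ene-1-carbaldehyde, via ozonide 3 (not isolated), via keto aldehyde 4 (not isolated)
Conditions: O3, CH2Cl2, −78 °C; Me2S, −78 °C → rt; then piperidine (0.3 equiv), AcOH (0.3 equiv), toluene, 80 °C
Reagents that add atoms: ozone ([O-][O+]=O)
Why: Ozonolysis with reductive work-up cleaves the ring alkene to keto aldehyde 4, whose aldehyde enamine closes ring A onto the methyl ketone and dehydrates (intramolecular aldol condensation), the ring contraction well known for p-menthenes such as limonene; no stereocentre is formed and C4, which has no α-hydrogen left in 5, is untouched.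

Step 3
Reactants: 5 (R)-2-methyl-5-(propan-2-yl)-5-(triethylsilyloxy)cyclopent-1-ene-1-carbaldehyde
Product: 6 (R)-1-ethenyl-2-methyl-5-(propan-2-yl)-5-(triethylsilyloxy)cyclopent-1-ene
Conditions: Ph3PCH3Br, KOt-Bu, THF, 0 °C → rt
Reagents that add atoms: methyltriphenylphosphonium bromide (C[P+](c1ccccc1)(c1ccccc1)c1ccccc1.[Br-])
Why: Wittig methylenation of the hindered but non-enolisable enal gives the 1-vinylcyclopentene (C1=C5–C6=C7), and no stereocentre is involved.

Step 4
Reactants: 7 ethyl diazoacetate; 8 [(4-methoxybenzyl)oxy]acetaldehyde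
Product: 9 ethyl 2-diazo-3-hydroxy-4-[(4-methoxybenzyl)oxy]butanoate (racemic)
Conditions: DBU (20 mol %), MeCN, rt
Reagents that add atoms: none
Why: Base-catalysed aldol-type addition of the acidic C–H of a diazoacetate to an aldehyde is a standard entry to β-hydroxy-α-diazo esters, and the new carbinol centre is lost in the next step.

Step 5
Reactants: 9 ethyl 2-diazo-3-hydroxy-4-[(4-methoxybenzyl)oxy]butanoate
Product: 11 ethyl (E)-2-diazo-4-[(4-methoxybenzyl)oxy]but-3-enoate, via dichlorophosphate 10 (not isolated)
Conditions: POCl3, Et3N, CH2Cl2, 0 °C → rt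
Reagents that add atoms: none
Why: Dehydration of β-hydroxy-α-diazo esters with POCl3/Et3N (phosphorylation, loss of dichlorophosphate, deprotonation at C4) is the usual route to vinyldiazoacetates, and the conjugated (E)-enol ether should predominate because the Z isomer pushes the alkoxy group against the diazo ester.

Step 6
Reactants: 6 (R)-1-ethenyl-2-methyl-5-(propan-2-yl)-5-(triethylsilyloxy)cyclopent-1-ene; 11 ethyl (E)-2-diazo-4-[(4-methoxybenzyl)oxy]but-3-enoate
Product: 13 ethyl (1S,4R,10R)-10-[(4-methoxybenzyl)oxy]-4-(triethylsilyloxy)dauca-5,8-dien-14-oate, via divinylcyclopropane 12 (not isolated)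
Conditions: Rh2(S-DOSP)4 (1 mol %), pentane/toluene, −40 °C, slow addition of 11 (1.5 equiv); then toluene, 80 °C
Reagents that add atoms: none
Why: The rhodium carbenoid formed from 11 by loss of N2 adds to the terminal C6=C7 bond of 6 to give the cis-divinylcyclopropane 12 (alkoxyvinyl group on C8 cis to the cyclopentenyl group on C6), and on warming 12 undergoes a Cope rearrangement through the boat transition state in which the strained C6–C8 bond breaks and the C1–C10 bond forms; the closest known reaction type is the tandem cyclopropanation/Cope rearrangement (formal [4+3] cycloaddition) of vinyldiazoacetates with 1,3-dienes, including 1-vinylcycloalkenes that give quaternary centres. The three-membered ring closes by [2+1] carbene transfer and ring B closes as a seven-membered ring by the [3,3]-sigmatropic shift, driven by release of cyclopropane strain, while ring A is only a spectator. C1 and C10 are set relative to each other by the boat geometry: the methyl group on C1 is the inward (Z-placed) and the ether oxygen on C10 the outward (E-placed) substituent of the two termini, so they end trans on ring B. Both are set relative to C4 by the configuration of 12 (1R,2S), which is imposed by the chiral catalyst, whose (S)-enantiomer is known to give (1R,2S)-cyclopropanes from terminal alkenes and donor/acceptor diazo esters; if the sense on this diene proved opposite, the (R)-catalyst would be used. The step needs attack at the monosubstituted C6=C7 bond and not at the tetrasubstituted C1=C5 bond, and reaction at the carbenoid carbon and not at the vinylogous terminus; the first is secured by the inertness of tetrasubstituted alkenes toward donor/acceptor carbenoids, the second by the substituent on the vinyl terminus and the hydrocarbon solvent. The (E)-geometry of 11 is essential, since a Z-enol ether would lead to the C10 epimer.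

Step 7
Reactants: 13 ethyl (1S,4R,10R)-10-[(4-methoxybenzyl)oxy]-4-(triethylsilyloxy)dauca-5,8-dien-14-oate
Product: 15 ethyl (1S,4R,5S,6S,10R)-6-hydroxy-10-[(4-methoxybenzyl)oxy]-4-(triethylsilyloxy)dauc-8-en-14-oate, via alkylborane 14 (not isolated)
Conditions: BH3·THF, THF, 0 °C → rt; then NaBO3·4H2O, H2O, rt
Reagents that add atoms: sodium perborate tetrahydrate ([Na+].[O-]OB=O.O.O.O.O)
Why: In this hydroboration–oxidation borane should add syn to C5=C6 with boron at the less substituted C6 and from the α face, opposite the pseudoaxial C1 methyl group and the C4 silyloxy group (the sense that gives trans-fused products from angular-methyl hydrindenes and 5-ene steroids), which sets C5 (H α, trans ring fusion) and C6 (oxygen α, cis to H-5) at once, while C8=C9 is deactivated by conjugation with the ester and perborate oxidises the C–B bond with retention without touching the ester.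

Step 8
Reactants: 15 ethyl (1S,4R,5S,6S,10R)-6-hydroxy-10-[(4-methoxybenzyl)oxy]-4-(triethylsilyloxy)dauc-8-en-14-oate
Product: 16 (1S,4R,5S,6S,10R)-10-[(4-methoxybenzyl)oxy]-4-(triethylsilyloxy)dauc-8-ene-6,14-diol
Conditions: i-Bu2AlH, CH2Cl2, −78 → 0 °C; aq. potassium sodium tartrate
Reagents that add atoms: none
Why: 1,2-Reduction of the conjugated ester by i-Bu2AlH gives the primary allylic alcohol, the silyl and benzyl ethers are inert, and no stereocentre is involved.

Step 9
Reactants: 16 (1S,4R,5S,6S,10R)-10-[(4-methoxybenzyl)oxy]-4-(triethylsilyloxy)dauc-8-ene-6,14-diol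
Product: 18 (1S,4R,5S,6S,10R)-10-[(4-methoxybenzyl)oxy]-4-(triethylsilyloxy)dauc-8-en-6-ol, via mesylate 17 (not isolated)
Conditions: MsCl (1.1 equiv), Et3N, CH2Cl2, −40 °C; then LiBHEt3, THF, −40 → 0 °C
Reagents that add atoms: none
Why: Selective sulfonylation of the primary allylic hydroxyl over the hindered secondary C6 hydroxyl, followed by SN2 displacement of the allylic mesylate by hydride at the unhindered primary carbon (the SN2′ position C9 is flanked by C10 and the quaternary C1), turns C14 into the C8 methyl group without touching a stereocentre.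

Step 10
Reactants: 18 (1S,4R,5S,6S,10R)-10-[(4-methoxybenzyl)oxy]-4-(triethylsilyloxy)dauc-8-en-6-ol; 19 4-methoxybenzoyl chloride
Product: 20 (1S,4R,5S,6S,10R)-10-[(4-methoxybenzyl)oxy]-4-(triethylsilyloxy)dauc-8-en-6-yl 4-methoxybenzoate
Conditions: Et3N, 4-(dimethylamino)pyridine, CH2Cl2, 40 °C
Reagents that add atoms: none
Why: Acylation under nucleophilic catalysis takes the only free hydroxyl, the secondary C6 alcohol, with retention.

Step 11
Reactants: 20 (1S,4R,5S,6S,10R)-10-[(4-methoxybenzyl)oxy]-4-(triethylsilyloxy)dauc-8-en-6-yl 4-methoxybenzoate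
Product: 21 (1S,4R,5S,6S,10R)-10-hydroxy-4-(triethylsilyloxy)dauc-8-en-6-yl 4-methoxybenzoate
Conditions: DDQ, CH2Cl2/pH 7 buffer, 0 °C
Reagents that add atoms: none
Why: Oxidative cleavage of the 4-methoxybenzyl ether by DDQ (hydride abstraction, then hydrolysis of the oxocarbenium ion) frees the C10 hydroxyl with retention, while the tertiary silyl ether and the benzoate, which has no benzylic C–H, survive and no free hydroxyl is near enough to form a benzylidene acetal.

Step 12
Reactants: 21 (1S,4R,5S,6S,10R)-10-hydroxy-4-(triethylsilyloxy)dauc-8-en-6-yl 4-methoxybenzoate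
Product: 22 (1S,4R,5S,6S,10R)-10-acetoxy-4-(triethylsilyloxy)dauc-8-en-6-yl 4-methoxybenzoate
Conditions: Ac2O, pyridine, 4-(dimethylamino)pyridine (cat.), CH2Cl2, rt
Reagents that add atoms: acetic anhydride (CC(=O)OC(C)=O)
Why: Standard acetylation of the secondary allylic C10 hydroxyl with retention; C4 is still silylated, so no selectivity is required.

Step 13
Reactants: 22 (1S,4R,5S,6S,10R)-10-acetoxy-4-(triethylsilyloxy)dauc-8-en-6-yl 4-methoxybenzoate
Product: 23 target, (1S,4R,5S,6S,10R)-10-acetoxy-4-hydroxydauc-8-en-6-yl 4-methoxybenzoate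
Conditions: HF·pyridine, pyridine, THF, 0 °C → rt
Reagents that add atoms: none
Why: Fluoride-mediated cleavage of the tertiary triethylsilyl ether under buffered, weakly acidic conditions leaves the allylic acetate, the benzoate and the trisubstituted alkene intact and gives the target.

Compound list
1 | (S)-(+)-terpinen-4-ol, (S)-4-methyl-1-(propan-2-yl)cyclohex-3-en-1-ol | CC1=CC[C@@](O)(CC1)C(C)C | starting material
2 | (S)-terpinen-4-yl triethylsilyl ether | CC1=CC[C@@](O[Si](CC)(CC)CC)(CC1)C(C)C | intermediate
3 | ozonide (1,2,4-trioxolane) of 2, configuration at the two ozonide carbons open | CC12CC[C@@](O[Si](CC)(CC)CC)(C(C)C)CC(OO1)O2 | intermediate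
4 | (S)-6-oxo-3-(propan-2-yl)-3-(triethylsilyloxy)heptanal | O=CC[C@@](O[Si](CC)(CC)CC)(CCC(C)=O)C(C)C | intermediate
5 | (R)-2-methyl-5-(propan-2-yl)-5-(triethylsilyloxy)cyclopent-1-ene-1-carbaldehyde (ring A with C6 as the aldehyde) | O=CC1=C(C)CC[C@@]1(O[Si](CC)(CC)CC)C(C)C | intermediate
6 | (R)-1-ethenyl-2-methyl-5-(propan-2-yl)-5-(triethylsilyloxy)cyclopent-1-ene | C=CC1=C(C)CC[C@@]1(O[Si](CC)(CC)CC)C(C)C | intermediate
7 | ethyl diazoacetate | CCOC(=O)C=[N+]=[N-] | starting material
8 | [(4-methoxybenzyl)oxy]acetaldehyde | COc1ccc(COCC=O)cc1 | starting material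
9 | ethyl 2-diazo-3-hydroxy-4-[(4-methoxybenzyl)oxy]butanoate (racemic) | CCOC(=O)C(=[N+]=[N-])C(O)COCc1ccc(OC)cc1 | intermediate
10 | dichlorophosphate ester of 9 (at the C3 oxygen) | CCOC(=O)C(=[N+]=[N-])C(COCc1ccc(OC)cc1)OP(Cl)(Cl)=O | intermediate
11 | ethyl (E)-2-diazo-4-[(4-methoxybenzyl)oxy]but-3-enoate | CCOC(=O)C(=[N+]=[N-])/C=C/OCc1ccc(OC)cc1 | intermediate
12 | ethyl (1R,2S)-1-{(E)-2-[(4-methoxybenzyl)oxy]ethenyl}-2-[(5R)-2-methyl-5-(propan-2-yl)-5-(triethylsilyloxy)cyclopent-1-en-1-yl]cyclopropane-1-carboxylate (the two alkenyl groups cis) | CCOC(=O)[C@]1(/C=C/OCc2ccc(OC)cc2)C[C@H]1C1=C(C)CC[C@@]1(O[Si](CC)(CC)CC)C(C)C | intermediate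
13 | ethyl (1S,4R,10R)-10-[(4-methoxybenzyl)oxy]-4-(triethylsilyloxy)dauca-5,8-dien-14-oate (C10 oxygen trans to the C1 methyl group) | CCOC(=O)C1=C[C@@H](OCc2ccc(OC)cc2)[C@@]3(C)CC[C@@](O[Si](CC)(CC)CC)(C(C)C)C3=CC1 | intermediate
14 | C6 alkylborane from 13 (BH2 on C6 and H on C5, both α) | B[C@H]1CC(C(=O)OCC)=C[C@@H](OCc2ccc(OC)cc2)[C@@]3(C)CC[C@@](O[Si](CC)(CC)CC)(C(C)C)[C@H]13 | intermediate
15 | ethyl (1S,4R,5S,6S,10R)-6-hydroxy-10-[(4-methoxybenzyl)oxy]-4-(triethylsilyloxy)dauc-8-en-14-oate (H-5 trans to the C1 methyl group, C6–OH cis to H-5) | O[C@H]1CC(C(=O)OCC)=C[C@@H](OCc2ccc(OC)cc2)[C@@]3(C)CC[C@@](O[Si](CC)(CC)CC)(C(C)C)[C@H]13 | intermediate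
16 | (1S,4R,5S,6S,10R)-10-[(4-methoxybenzyl)oxy]-4-(triethylsilyloxy)dauc-8-ene-6,14-diol | O[C@H]1CC(CO)=C[C@@H](OCc2ccc(OC)cc2)[C@@]3(C)CC[C@@](O[Si](CC)(CC)CC)(C(C)C)[C@H]13 | intermediate
17 | 14-O-methanesulfonate of 16 | O[C@H]1CC(COS(C)(=O)=O)=C[C@@H](OCc2ccc(OC)cc2)[C@@]3(C)CC[C@@](O[Si](CC)(CC)CC)(C(C)C)[C@H]13 | intermediate
18 | (1S,4R,5S,6S,10R)-10-[(4-methoxybenzyl)oxy]-4-(triethylsilyloxy)dauc-8-en-6-ol | O[C@H]1CC(C)=C[C@@H](OCc2ccc(OC)cc2)[C@@]3(C)CC[C@@](O[Si](CC)(CC)CC)(C(C)C)[C@H]13 | intermediate
19 | 4-methoxybenzoyl chloride | COc1ccc(cc1)C(Cl)=O | starting material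
20 | (1S,4R,5S,6S,10R)-10-[(4-methoxybenzyl)oxy]-4-(triethylsilyloxy)dauc-8-en-6-yl 4-methoxybenzoate | COc1ccc(cc1)C(=O)O[C@H]1CC(C)=C[C@@H](OCc2ccc(OC)cc2)[C@@]3(C)CC[C@@](O[Si](CC)(CC)CC)(C(C)C)[C@H]13 | intermediate
21 | (1S,4R,5S,6S,10R)-10-hydroxy-4-(triethylsilyloxy)dauc-8-en-6-yl 4-methoxybenzoate | COc1ccc(cc1)C(=O)O[C@H]1CC(C)=C[C@@H](O)[C@@]2(C)CC[C@@](O[Si](CC)(CC)CC)(C(C)C)[C@H]12 | intermediate
22 | (1S,4R,5S,6S,10R)-10-acetoxy-4-(triethylsilyloxy)dauc-8-en-6-yl 4-methoxybenzoate | COc1ccc(cc1)C(=O)O[C@H]1CC(C)=C[C@@H](OC(C)=O)[C@@]2(C)CC[C@@](O[Si](CC)(CC)CC)(C(C)C)[C@H]12 | intermediate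
23 | target, (1S,4R,5S,6S,10R)-10-acetoxy-4-hydroxydauc-8-en-6-yl 4-methoxybenzoate | COc1ccc(cc1)C(=O)O[C@H]1CC(C)=C[C@@H](OC(C)=O)[C@@]2(C)CC[C@@](O)(C(C)C)[C@H]12 | target

Total step count: 13. Longest linear sequence: 11 steps (steps 1–3 and 6–13); steps 4 and 5 make the second fragment.

Steps most likely to fail

1. Step 6. The electron-rich carbenoid may be diverted (attack at its vinylogous terminus, C–H insertion into the benzylic ether, dimerisation). The face selectivity may erode if catalyst and substrate are mismatched, and the Cope shift may be slow at the fully substituted C1 terminus. Fallback: the carbene would be placed on the ring A fragment, which removes the alkoxy-substituted carbenoid and the ester altogether. It would set out from 5. Zn(Hg) and 1,2-bis(chlorodimethylsilyl)ethane in ether at reflux would turn the aldehyde into an organozinc carbenoid at C6, a reaction known for aryl and α,β-unsaturated aldehydes. This would cyclopropanate the 3,4-double bond of (E)-3-methylbuta-1,3-dien-1-yl acetate F1 (from 3-methylbut-2-enal and isopropenyl acetate) to the divinylcyclopropane F2. Warming would give the cycloheptadiene acetate F3, with the C8 methyl group and the C10 acetate already in place. There would be no catalyst control over the face relative to C4, so the C1,C10-diastereomer would have to be separated. Hydroboration/oxidation as in step 7 (C8=C9 slowed by the allylic acetate) would give alcohol F4, and acylation with 19 would come back to the route at 22.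

2. Step 7. Borane may attack the β face or give a mixture of faces, and slow reduction of the conjugated ester may compete. Fallback: the reagent would be delivered from the α-oriented C10 oxygen through a temporary silicon tether. Setting out from 13, DDQ would free the C10 hydroxyl (alcohol F5) and (HMe2Si)2NH would give the dimethylsilyl ether F6. Pt2(dvtms)3 (zerovalent platinum complex of 1,3-divinyltetramethyldisiloxane) would then effect intramolecular hydrosilylation to the six-membered cyclic siloxane F7. Silicon would go to C6 and hydrogen to C5 on the α face, because attack at the fully substituted C5 is blocked. Tamao–Fleming oxidation (KF, KHCO3, H2O2) would give diol F8 with retention at C6. Reduction with i-Bu2AlH (triol F9) and deoxygenation at C14 as in step 9 would give diol F10. Its C6 hydroxyl is less hindered than the neopentylic C10 hydroxyl and would be acylated selectively with 19, which comes back to the route at 21.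

3. Step 5. The dehydration may give E/Z mixtures, or the diazo enol ether may decompose (cyclisation to a pyrazole, hydrolysis of the enol ether). Fallback: the diazo group would be introduced last by diazo transfer onto a preformed enoate. Setting out from 8, Wittig reaction with Ph3P=CHCO2Et would give ethyl (E)-4-[(4-methoxybenzyl)oxy]but-2-enoate F11. Deconjugative diazo transfer (4-acetamidobenzenesulfonyl azide, DBU, MeCN, 0 °C), the usual preparation of vinyldiazoacetates from enoates with γ-hydrogens, would give 11 and come back to the route there.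

Further compounds
F1 | step 6 | (E)-3-methylbuta-1,3-dien-1-yl acetate | CC(=O)O/C=C/C(C)=C
F2 | step 6 | cis-divinylcyclopropane from 5 and F1: C6(H)(cyclopentenyl)–C7H2–C8(CH3)[(E)-2-acetoxyethenyl], alkenyl groups cis | CC(=O)O/C=C/[C@@]1(C)C[C@H]1C1=C(C)CC[C@@]1(O[Si](CC)(CC)CC)C(C)C
F3 | step 6 | (1S,4R,10R)-4-(triethylsilyloxy)dauca-5,8-dien-10-yl acetate | CC1=C[C@@H](OC(C)=O)[C@@]2(C)CC[C@@](O[Si](CC)(CC)CC)(C(C)C)C2=CC1
F4 | step 6 | (1S,4R,5S,6S,10R)-6-hydroxy-4-(triethylsilyloxy)dauc-8-en-10-yl acetate | O[C@H]1CC(C)=C[C@@H](OC(C)=O)[C@@]2(C)CC[C@@](O[Si](CC)(CC)CC)(C(C)C)[C@H]12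
F5 | step 7 | ethyl (1S,4R,10R)-10-hydroxy-4-(triethylsilyloxy)dauca-5,8-dien-14-oate | CCOC(=O)C1=C[C@@H](O)[C@@]2(C)CC[C@@](O[Si](CC)(CC)CC)(C(C)C)C2=CC1
F6 | step 7 | 10-O-dimethylsilyl ether of F5 | CCOC(=O)C1=C[C@@H](O[SiH](C)C)[C@@]2(C)CC[C@@](O[Si](CC)(CC)CC)(C(C)C)C2=CC1
F7 | step 7 | cyclic siloxane from F6: O10–SiMe2–C6 six-membered ring, Si on C6 and H on C5 both α | CCOC(=O)C1=C[C@H]2O[Si](C)(C)[C@@H](C1)[C@H]3[C@](O[Si](CC)(CC)CC)(C(C)C)CC[C@]23C
F8 | step 7 | ethyl (1S,4R,5S,6S,10R)-6,10-dihydroxy-4-(triethylsilyloxy)dauc-8-en-14-oate | O[C@H]1CC(C(=O)OCC)=C[C@@H](O)[C@@]2(C)CC[C@@](O[Si](CC)(CC)CC)(C(C)C)[C@H]12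
F9 | step 7 | (1S,4R,5S,6S,10R)-4-(triethylsilyloxy)dauc-8-ene-6,10,14-triol | O[C@H]1CC(CO)=C[C@@H](O)[C@@]2(C)CC[C@@](O[Si](CC)(CC)CC)(C(C)C)[C@H]12
F10 | step 7 | (1S,4R,5S,6S,10R)-4-(triethylsilyloxy)dauc-8-ene-6,10-diol | O[C@H]1CC(C)=C[C@@H](O)[C@@]2(C)CC[C@@](O[Si](CC)(CC)CC)(C(C)C)[C@H]12
F11 | step 5 | ethyl (E)-4-[(4-methoxybenzyl)oxy]but-2-enoate | CCOC(=O)/C=C/COCc1ccc(OC)cc1
A1 | direct plan | bicyclic enone with the saturated ketone masked as a dioxolane (enone ketal) | O=C1CC[C@@]2(C)C(=C1)CC(C)CC21OCCO1
A2 | direct plan | C5 monomesylate of the cis-decalin 4,5,6-triol ketal | CC(C)[C@]1(O)CC[C@@]2(C)[C@@](O)([C@H]1OS(C)(=O)=O)CC(C)CC21OCCO1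
A3 | direct plan | hydroazulene C10 enone carrying the C6 4-methoxybenzoate and the free C4 hydroxyl | COc1ccc(cc1)C(=O)O[C@H]1CC(C)=CC(=O)[C@@]2(C)CC[C@@](O)(C(C)C)[C@H]12
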